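## Plan

1. Numbering: ring C1 (C=O), C2 (C–CH3) and C3 (CH) carry the epoxide, C4 (CH2), C5 (side chain), C6 (O‑angeloyl); side chain C1'–C7', with C2' on C5 and the carbinol at C3'.
2. Retrosynthesis: both angelates are cut first (C6–O and C3'–O acyl bonds). The epoxide oxygen is cut next (carbinol‑directed epoxidation of a 2‑methylcyclohex‑2‑enone after temporary reduction of C1). The enone ring is then cut at C1–C2 and C3–C4 into a cyclobutanone (C1, C6, C5, C4) and a silylated propyne (C2, C3). The side chain is cut last at C2'–C3'.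
3. Enabling feature: C2–C3 of the epoxy ketone is a masked alkene (an alkyne one level lower) lying between the carbonyl C1 and the methylene C4. The other ring atoms C1–C6–C5–C4 can therefore be stored as a strained four‑membered ketone whose C1–C4 bond is exchanged for two bonds to the alkyne.
4. Forward order: enol triflate plus 4‑methylpent‑3‑enal (chain joined at C2'–C3'); unmasking, desymmetrisation and α‑oxygenation of the cyclobutanone; nickel‑catalysed ring expansion to the only carbocycle; desilylation; double angeloylation; epoxide last.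
5. Stereochemistry: C3' from a chiral chromium catalyst; C5 from a chiral lithium amide; C6 (anti to C5), the temporary C1 carbinol and the C2/C3 epoxide by substrate control relayed from C5; angelate geometry bought with angelic acid.

Key step: step 9

Remark: the enantiomer of the ligand in step 4 is to be the one that gives (S)-9, and that of the lithium amide in step 6 is assigned by analogy with simpler substrates; the antipode of either controller is equally available.

## Route

Step 1
Reactants: 1 methyl 3,3-dimethoxycyclobutane-1-carboxylate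
Product: 3 1-(3,3-dimethoxycyclobutyl)ethan-1-one, via Weinreb amide 2 (not isolated)
Conditions: MeNH(OMe)·HCl, i-PrMgCl, THF, −20 °C; then MeMgBr, 0 °C; aq NH4Cl
Reagents that add atoms: methylmagnesium bromide, C[Mg]Br; N,O-dimethylhydroxylamine hydrochloride, CNOC.Cl (its atoms are in 2 only)
Why: Weinreb ketone synthesis run in one pot; the chelated magnesium tetrahedral intermediate should stop the addition at the ketone, and the dimethyl ketal is inert to Grignard reagents.

Step 2
Reactants: 3 1-(3,3-dimethoxycyclobutyl)ethan-1-one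
Product: 4 1-(3,3-dimethoxycyclobutyl)ethenyl trifluoromethanesulfonate
Conditions: KN(SiMe3)2, THF, −78 °C; PhNTf2, −78 → 0 °C
Reagents that add atoms: N-phenylbis(trifluoromethanesulfonimide), O=S(=O)(N(c1ccccc1)S(=O)(=O)C(F)(F)F)C(F)(F)F
Why: kinetic enolate O‑triflation; deprotonation should occur at the methyl group, because the cyclobutyl methine is hindered and would give a strained exocyclic enolate.

Step 3
Reactants: 5 4-methylpent-3-en-1-ol
Product: 6 4-methylpent-3-enal
Conditions: Dess–Martin periodinane, NaHCO3, CH2Cl2, 0 °C → rt; used crude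
Reagents that add atoms: none
Why: Dess–Martin oxidation under buffered, non‑enolising conditions should give the β,γ‑unsaturated aldehyde without migration of the double bond into conjugation.

Step 4
Reactants: 4 1-(3,3-dimethoxycyclobutyl)ethenyl trifluoromethanesulfonate; 6 4-methylpent-3-enal
Product: 9 3-[(3S)-3-hydroxy-6-methylhepta-1,5-dien-2-yl]cyclobutan-1-one, via trimethylsilyl ether 7 (not isolated), via hydroxy ketal 8 (not isolated)
Conditions: CrCl2 (10 mol %), chiral (4,5-dihydrooxazol-2-yl)aryl methanesulfonamide ligand (11 mol %), Et3N (cat.), NiCl2(2,9-dimethyl-1,10-phenanthroline) (2 mol %), Mn, LiCl, Me3SiCl, MeCN, rt; then 1 M aq HCl, THF, rt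
Reagents that add atoms: water, O; chlorotrimethylsilane, C[Si](C)(C)Cl (its atoms are in 7 only)
Why: catalytic asymmetric Nozaki–Hiyama–Kishi coupling; zerovalent nickel should insert into the C–OTf bond and hand the alkenyl group to chromium, whose chiral sulfonamide complex differentiates the aldehyde faces and sets C3' (S) by reagent control, Mn and Me3SiCl turn the chromium over, and the acidic work‑up cleaves the trimethylsilyl ether and the dimethyl ketal.

Step 5
Reactants: 9 3-[(3S)-3-hydroxy-6-methylhepta-1,5-dien-2-yl]cyclobutan-1-one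
Product: 10 3-[(3S)-3-{[tert-butyl(dimethyl)silyl]oxy}-6-methylhepta-1,5-dien-2-yl]cyclobutan-1-one
Conditions: t-BuMe2SiCl, imidazole, DMF, rt
Reagents that add atoms: tert-butylchlorodimethylsilane, CC(C)(C)[Si](C)(C)Cl
Why: standard imidazole‑promoted silylation of a secondary alcohol; the ether masks the allylic oxygen against the strong base of step 6 and the zerovalent nickel of step 9.

Step 6
Reactants: 10 3-[(3S)-3-{[tert-butyl(dimethyl)silyl]oxy}-6-methylhepta-1,5-dien-2-yl]cyclobutan-1-one
Product: 11 {[(3R)-3-[(3S)-3-{[tert-butyl(dimethyl)silyl]oxy}-6-methylhepta-1,5-dien-2-yl]cyclobut-1-en-1-yl]oxy}triethylsilane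
Conditions: (S,S)-bis(1-phenylethyl)amine, n-BuLi, THF, 0 °C; then Et3SiCl and 10, −100 °C (internal quench)
Reagents that add atoms: chlorotriethylsilane, CC[Si](CC)(CC)Cl
Why: desymmetrising deprotonation of a 3‑substituted cyclobutanone with a C2‑symmetric chiral lithium amide and in situ silylation; the base should select one of the two α‑methylene groups (diastereotopic only through the remote C3' centre) and so create the ring stereocentre, the future C5, by reagent control.

Step 7
Reactants: 11 {[(3R)-3-[(3S)-3-{[tert-butyl(dimethyl)silyl]oxy}-6-methylhepta-1,5-dien-2-yl]cyclobut-1-en-1-yl]oxy}triethylsilane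
Product: 13 (2S,3S)-3-[(3S)-3-{[tert-butyl(dimethyl)silyl]oxy}-6-methylhepta-1,5-dien-2-yl]-2-[(triethylsilyl)oxy]cyclobutan-1-one, via silyloxy epoxide 12 (not isolated)
Conditions: dimethyldioxirane (1.0 equiv, acetone solution), CH2Cl2, −78 °C; then warm to rt
Reagents that add atoms: dimethyldioxirane, CC1(C)OO1
Why: Rubottom oxidation; the dioxirane should epoxidise the electron‑rich silyl enol ether much faster than the trisubstituted alkene and on the face anti to the ring substituent, and a 1,4‑silyl shift opens the epoxide to the trans α‑silyloxy ketone, setting the future C6 (S) by substrate control.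

Step 8
Reactants: 14 prop-1-yn-1-ylmagnesium bromide; 15 benzyl(chloro)dimethylsilane
Product: 16 benzyldimethyl(prop-1-yn-1-yl)silane
Conditions: THF, 0 °C → rt
Reagents that add atoms: none
Why: silylation of an alkynyl Grignard reagent; the benzyldimethylsilyl group is chosen because it later steers the alkyne orientation and can be cleaved from sp2 carbon by fluoride.

Step 9
Reactants: 13 (2S,3S)-3-[(3S)-3-{[tert-butyl(dimethyl)silyl]oxy}-6-methylhepta-1,5-dien-2-yl]-2-[(triethylsilyl)oxy]cyclobutan-1-one; 16 benzyldimethyl(prop-1-yn-1-yl)silane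
Product: 17 (5S,6S)-3-[benzyl(dimethyl)silyl]-5-[(3S)-3-{[tert-butyl(dimethyl)silyl]oxy}-6-methylhepta-1,5-dien-2-yl]-2-methyl-6-[(triethylsilyl)oxy]cyclohex-2-en-1-one
Conditions: Ni(cod)2 (10 mol %), PCy3 (20 mol %), 16 (2 equiv), toluene, 100 °C
Reagents that add atoms: none
Why: Zerovalent nickel should couple the C=O of 13 and the alkyne of 16 by oxidative cyclisation to a spiro oxanickelacyclopentene in which the methyl‑bearing alkyne carbon is bonded to the former carbonyl carbon (C1–C2); β‑carbon elimination then opens the strained four‑membered ring at C1–C4, and reductive elimination from the seven‑membered nickelacycle joins C4 to the silyl‑bearing carbon (C3–C4). The closest known reaction type is the nickel‑catalysed intermolecular insertion of alkynes into cyclobutanones and azetidin‑3‑ones, a formal [4+2] ring expansion. The one ring formed, the cyclohexenone, closes by C(sp3)–C(sp2) reductive elimination, so the four‑membered ring grows to six in a single catalytic turnover. No new stereocentre is created; C5 and C6 take no part in any bond change and are carried over from 13 with retention. Two selectivities are needed: the alkyne orientation, secured by the silyl group, which prefers the position next to nickel and thereby places CH3 on C2; and cleavage of the CH2–C(=O) bond rather than the CH(OSiEt3)–C(=O) bond, secured by transfer of the less hindered primary carbon to nickel, as with 2‑substituted azetidin‑3‑ones. Loss of a β‑hydride from the alkylnickel should be outrun by reductive elimination within the nickelacycle.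

Step 10
Reactants: 17 (5S,6S)-3-[benzyl(dimethyl)silyl]-5-[(3S)-3-{[tert-butyl(dimethyl)silyl]oxy}-6-methylhepta-1,5-dien-2-yl]-2-methyl-6-[(triethylsilyl)oxy]cyclohex-2-en-1-one
Product: 18 (5S,6S)-6-hydroxy-5-[(3S)-3-hydroxy-6-methylhepta-1,5-dien-2-yl]-2-methylcyclohex-2-en-1-one
Conditions: Bu4NF (5 equiv), CuI (20 mol %), wet THF, 0 °C → rt, argon; aq NH4Cl
Reagents that add atoms: none
Why: fluoride‑mediated global desilylation; both silyl ethers are cleaved, and the benzyldimethylsilyl group should lose its benzyl group to fluoride and then undergo protodesilylation of the alkenyl–silicon bond (known for alkenyl benzyldimethylsilanes), here helped by the electron‑poor enone carbon.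

Step 11
Reactants: 18 (5S,6S)-6-hydroxy-5-[(3S)-3-hydroxy-6-methylhepta-1,5-dien-2-yl]-2-methylcyclohex-2-en-1-one; 19 angelic acid [(2Z)-2-methylbut-2-enoic acid]
Product: 20 (1S,6S)-3-methyl-6-[(3S)-6-methyl-3-{[(2Z)-2-methylbut-2-enoyl]oxy}hepta-1,5-dien-2-yl]-2-oxocyclohex-3-en-1-yl (2Z)-2-methylbut-2-enoate
Conditions: 19 (4 equiv), 2,4,6-trichlorobenzoyl chloride (4 equiv), Et3N, toluene, rt; then 18, 80 °C, argon, no nucleophilic catalyst
Reagents that add atoms: none
Why: Yamaguchi‑type mixed‑anhydride esterification of both secondary alcohols; the hindered trichlorobenzoyl carbonyl directs attack to the angeloyl carbonyl, and leaving out a nucleophilic amine catalyst should preserve the Z geometry.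

Step 12
Reactants: 20 (1S,6S)-3-methyl-6-[(3S)-6-methyl-3-{[(2Z)-2-methylbut-2-enoyl]oxy}hepta-1,5-dien-2-yl]-2-oxocyclohex-3-en-1-yl (2Z)-2-methylbut-2-enoate
Product: 21 (1S,2S,6S)-2-hydroxy-3-methyl-6-[(3S)-6-methyl-3-{[(2Z)-2-methylbut-2-enoyl]oxy}hepta-1,5-dien-2-yl]cyclohex-3-en-1-yl (2Z)-2-methylbut-2-enoate
Conditions: NaBH4, CeCl3·7H2O, MeOH, −78 °C
Reagents that add atoms: none
Why: Luche 1,2‑reduction; axial hydride delivery to the half‑chair with the C5 and C6 substituents equatorial should give the equatorial C1 carbinol, trans to the C6 angelate and cis to the C5 side chain (substrate control, as for other 5‑substituted 2‑methylcyclohexenones), while the angelates are untouched at low temperature.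

Step 13
Reactants: 21 (1S,2S,6S)-2-hydroxy-3-methyl-6-[(3S)-6-methyl-3-{[(2Z)-2-methylbut-2-enoyl]oxy}hepta-1,5-dien-2-yl]cyclohex-3-en-1-yl (2Z)-2-methylbut-2-enoate
Product: 22 (1R,2R,3S,4S,6S)-2-hydroxy-1-methyl-4-[(3S)-6-methyl-3-{[(2Z)-2-methylbut-2-enoyl]oxy}hepta-1,5-dien-2-yl]-7-oxabicyclo[4.1.0]heptan-3-yl (2Z)-2-methylbut-2-enoate
Conditions: VO(acac)2 (5 mol %), t-BuOOH (decane solution), CH2Cl2, 0 °C → rt
Reagents that add atoms: tert-butyl hydroperoxide, CC(C)(C)OO
Why: hydroxyl‑directed vanadium‑catalysed epoxidation of an allylic alcohol; oxygen is delivered syn to the C1 carbinol, which sets both epoxide carbons cis to the C5 side chain, and the undirected prenyl and methylidene alkenes and the electron‑poor angelates should not compete.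

Step 14
Reactants: 22 (1R,2R,3S,4S,6S)-2-hydroxy-1-methyl-4-[(3S)-6-methyl-3-{[(2Z)-2-methylbut-2-enoyl]oxy}hepta-1,5-dien-2-yl]-7-oxabicyclo[4.1.0]heptan-3-yl (2Z)-2-methylbut-2-enoate
Product: 23 (1S,3S,4S,6S)-1-methyl-4-[(3S)-6-methyl-3-{[(2Z)-2-methylbut-2-enoyl]oxy}hepta-1,5-dien-2-yl]-2-oxo-7-oxabicyclo[4.1.0]heptan-3-yl (2Z)-2-methylbut-2-enoate
Conditions: Dess–Martin periodinane, NaHCO3, CH2Cl2, 0 °C → rt
Reagents that add atoms: none
Why: Dess–Martin oxidation of the epoxy alcohol to the epoxy ketone under buffered conditions; the temporary C1 stereocentre is removed, and the only enolisable centre, C6, already holds its more stable equatorial arrangement trans to C5.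

## Compound list

1 | methyl 3,3-dimethoxycyclobutane-1-carboxylate | COC(=O)C1CC(OC)(OC)C1 | starting material
2 | N-methoxy-N-methyl-3,3-dimethoxycyclobutane-1-carboxamide (Weinreb amide, formed in the flask) | CON(C)C(=O)C1CC(OC)(OC)C1 | intermediate
3 | 1-(3,3-dimethoxycyclobutyl)ethan-1-one | CC(=O)C1CC(OC)(OC)C1 | intermediate
4 | 1-(3,3-dimethoxycyclobutyl)ethenyl trifluoromethanesulfonate | C=C(OS(=O)(=O)C(F)(F)F)C1CC(OC)(OC)C1 | intermediate
5 | 4-methylpent-3-en-1-ol | CC(C)=CCCO | starting material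
6 | 4-methylpent-3-enal | CC(C)=CCC=O | intermediate
7 | {[(3S)-2-(3,3-dimethoxycyclobutyl)-6-methylhepta-1,5-dien-3-yl]oxy}trimethylsilane (formed in the flask) | C=C([C@H](CC=C(C)C)O[Si](C)(C)C)C1CC(OC)(OC)C1 | intermediate
8 | (3S)-2-(3,3-dimethoxycyclobutyl)-6-methylhepta-1,5-dien-3-ol (formed in the flask) | C=C([C@H](CC=C(C)C)O)C1CC(OC)(OC)C1 | intermediate
9 | 3-[(3S)-3-hydroxy-6-methylhepta-1,5-dien-2-yl]cyclobutan-1-one | C=C([C@H](CC=C(C)C)O)C1CC(=O)C1 | intermediate
10 | 3-[(3S)-3-{[tert-butyl(dimethyl)silyl]oxy}-6-methylhepta-1,5-dien-2-yl]cyclobutan-1-one | C=C([C@H](CC=C(C)C)O[Si](C)(C)C(C)(C)C)C1CC(=O)C1 | intermediate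
11 | {[(3R)-3-[(3S)-3-{[tert-butyl(dimethyl)silyl]oxy}-6-methylhepta-1,5-dien-2-yl]cyclobut-1-en-1-yl]oxy}triethylsilane | C=C([C@H](CC=C(C)C)O[Si](C)(C)C(C)(C)C)[C@@H]1CC(O[Si](CC)(CC)CC)=C1 | intermediate
12 | 3-[(3S)-3-{[tert-butyl(dimethyl)silyl]oxy}-6-methylhepta-1,5-dien-2-yl]-1-[(triethylsilyl)oxy]-5-oxabicyclo[2.1.0]pentane, oxirane oxygen anti to the C3 substituent (formed in the flask) | C=C([C@H](CC=C(C)C)O[Si](C)(C)C(C)(C)C)[C@@H]1C[C@@]2(O[Si](CC)(CC)CC)O[C@@H]12 | intermediate
13 | (2S,3S)-3-[(3S)-3-{[tert-butyl(dimethyl)silyl]oxy}-6-methylhepta-1,5-dien-2-yl]-2-[(triethylsilyl)oxy]cyclobutan-1-one | C=C([C@H](CC=C(C)C)O[Si](C)(C)C(C)(C)C)[C@@H]1CC(=O)[C@H]1O[Si](CC)(CC)CC | intermediate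
14 | prop-1-yn-1-ylmagnesium bromide | CC#C[Mg]Br | starting material
15 | benzyl(chloro)dimethylsilane | C[Si](C)(Cl)Cc1ccccc1 | starting material
16 | benzyldimethyl(prop-1-yn-1-yl)silane | CC#C[Si](C)(C)Cc1ccccc1 | intermediate
17 | (5S,6S)-3-[benzyl(dimethyl)silyl]-5-[(3S)-3-{[tert-butyl(dimethyl)silyl]oxy}-6-methylhepta-1,5-dien-2-yl]-2-methyl-6-[(triethylsilyl)oxy]cyclohex-2-en-1-one | C=C([C@H](CC=C(C)C)O[Si](C)(C)C(C)(C)C)[C@@H]1CC([Si](C)(C)Cc2ccccc2)=C(C)C(=O)[C@H]1O[Si](CC)(CC)CC | intermediate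
18 | (5S,6S)-6-hydroxy-5-[(3S)-3-hydroxy-6-methylhepta-1,5-dien-2-yl]-2-methylcyclohex-2-en-1-one | C=C([C@H](CC=C(C)C)O)[C@@H]1CC=C(C)C(=O)[C@H]1O | intermediate
19 | angelic acid, (2Z)-2-methylbut-2-enoic acid | C/C=C(/C)C(=O)O | starting material
20 | (1S,6S)-3-methyl-6-[(3S)-6-methyl-3-{[(2Z)-2-methylbut-2-enoyl]oxy}hepta-1,5-dien-2-yl]-2-oxocyclohex-3-en-1-yl (2Z)-2-methylbut-2-enoate | C=C([C@H](CC=C(C)C)OC(=O)/C(C)=C\C)[C@@H]1CC=C(C)C(=O)[C@H]1OC(=O)/C(C)=C\C | intermediate
21 | (1S,2S,6S)-2-hydroxy-3-methyl-6-[(3S)-6-methyl-3-{[(2Z)-2-methylbut-2-enoyl]oxy}hepta-1,5-dien-2-yl]cyclohex-3-en-1-yl (2Z)-2-methylbut-2-enoate | C=C([C@H](CC=C(C)C)OC(=O)/C(C)=C\C)[C@@H]1CC=C(C)[C@H](O)[C@H]1OC(=O)/C(C)=C\C | intermediate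
22 | (1R,2R,3S,4S,6S)-2-hydroxy-1-methyl-4-[(3S)-6-methyl-3-{[(2Z)-2-methylbut-2-enoyl]oxy}hepta-1,5-dien-2-yl]-7-oxabicyclo[4.1.0]heptan-3-yl (2Z)-2-methylbut-2-enoate | C=C([C@H](CC=C(C)C)OC(=O)/C(C)=C\C)[C@@H]1C[C@@H]2O[C@]2(C)[C@H](O)[C@H]1OC(=O)/C(C)=C\C | intermediate
23 | (1S,3S,4S,6S)-1-methyl-4-[(3S)-6-methyl-3-{[(2Z)-2-methylbut-2-enoyl]oxy}hepta-1,5-dien-2-yl]-2-oxo-7-oxabicyclo[4.1.0]heptan-3-yl (2Z)-2-methylbut-2-enoate | C=C([C@H](CC=C(C)C)OC(=O)/C(C)=C\C)[C@@H]1C[C@@H]2O[C@]2(C)C(=O)[C@H]1OC(=O)/C(C)=C\C | target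

## Step count and risks

Total step count: 14. Longest linear sequence: 12 steps (steps 1, 2, 4, 5, 6, 7, 9, 10, 11, 12, 13, 14); steps 3 and 8 are side branches.

Steps most likely to fail:

1. Step 9. The nickelacycle may break the ring bond to the silyloxy‑bearing carbon instead of the one to the methylene, the alkyne may insert in the reversed orientation, or the alkylnickel may lose a β‑hydride and give a ring‑opened enone. Fallback, setting out from 13 and coming back at 18: the same two bonds are made one after the other. Ethynylmagnesium bromide should add to the ketone of 13 to give (2S,3S)-3-[(3S)-3-{[tert-butyl(dimethyl)silyl]oxy}-6-methylhepta-1,5-dien-2-yl]-1-ethynyl-2-[(triethylsilyl)oxy]cyclobutan-1-ol F1 (carbinol configuration immaterial). Alkoxide‑directed anti‑carbomagnesiation with MeMgBr and CuI followed by I2 should give the (Z)-iodoalkenyl carbinol F2, with the methyl group fixed on the carbon bonded to the carbinol. Pd(PPh3)4 and Cs2CO3 in toluene at 90 °C should then bring about oxidative addition, palladium alkoxide formation, β‑carbon elimination of the less substituted ring bond and C–C reductive elimination, giving (5S,6S)-5-[(3S)-3-{[tert-butyl(dimethyl)silyl]oxy}-6-methylhepta-1,5-dien-2-yl]-2-methyl-6-[(triethylsilyl)oxy]cyclohex-2-en-1-one F3. Bu4NF in THF cleaves both silyl ethers of F3 and gives 18.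

2. Step 10. Cleavage of the alkenyl–silicon bond may stay incomplete, or the free α‑hydroxy enone may degrade under basic fluoride (enolisation, air oxidation). Fallback, setting out from 17 and coming back at 22: the silicon is kept until the epoxide is in place. HF·pyridine in THF should remove only the two silyl ethers and give (5S,6S)-3-[benzyl(dimethyl)silyl]-6-hydroxy-5-[(3S)-3-hydroxy-6-methylhepta-1,5-dien-2-yl]-2-methylcyclohex-2-en-1-one F4. Angeloylation as in step 11 gives the silylated bis‑angelate enone F5. Reduction as in step 12 gives the silylated allylic alcohol F6. Epoxidation with VO(acac)2 and t-BuOOH as in step 13 gives the epoxysilane F7. Bu4NF in THF at 0 °C should then cleave the carbon–silicon bond of the α,β‑epoxysilane with retention (a known reaction of epoxysilanes) and give 22.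

3. Step 6. The chiral amide may discriminate poorly between the two α‑methylene groups on this substrate, or select in the opposite sense. Fallback, setting out from 10 and coming back at 13: selection by the base is replaced by separation, which is possible because C3' is already fixed. LiN(i-Pr)2 and Et3SiCl should give 11 together with its ring epimer, the (3S)-cyclobutenyl silyl ether F8. Oxidation of the mixture as in step 7 gives 13 and the (2R,3R)-silyloxy ketone F9, which are diastereomers and should be separable by chromatography. F9 is returned to 10 with SmI2 in THF/MeOH (reductive removal of the α‑silyloxy group) and recycled.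

## Further compounds

F1 | step 9 | (2S,3S)-3-[(3S)-3-{[tert-butyl(dimethyl)silyl]oxy}-6-methylhepta-1,5-dien-2-yl]-1-ethynyl-2-[(triethylsilyl)oxy]cyclobutan-1-ol (C1 configuration not defined) | C=C([C@H](CC=C(C)C)O[Si](C)(C)C(C)(C)C)[C@@H]1CC(O)(C#C)[C@H]1O[Si](CC)(CC)CC
F2 | step 9 | (2S,3S)-3-[(3S)-3-{[tert-butyl(dimethyl)silyl]oxy}-6-methylhepta-1,5-dien-2-yl]-1-[(1Z)-1-iodoprop-1-en-2-yl]-2-[(triethylsilyl)oxy]cyclobutan-1-ol (C1 configuration not defined) | C=C([C@H](CC=C(C)C)O[Si](C)(C)C(C)(C)C)[C@@H]1CC(O)(/C(C)=C\I)[C@H]1O[Si](CC)(CC)CC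
F3 | step 9 | (5S,6S)-5-[(3S)-3-{[tert-butyl(dimethyl)silyl]oxy}-6-methylhepta-1,5-dien-2-yl]-2-methyl-6-[(triethylsilyl)oxy]cyclohex-2-en-1-one | C=C([C@H](CC=C(C)C)O[Si](C)(C)C(C)(C)C)[C@@H]1CC=C(C)C(=O)[C@H]1O[Si](CC)(CC)CC
F4 | step 10 | (5S,6S)-3-[benzyl(dimethyl)silyl]-6-hydroxy-5-[(3S)-3-hydroxy-6-methylhepta-1,5-dien-2-yl]-2-methylcyclohex-2-en-1-one | C=C([C@H](CC=C(C)C)O)[C@@H]1CC([Si](C)(C)Cc2ccccc2)=C(C)C(=O)[C@H]1O
F5 | step 10 | (1S,6S)-4-[benzyl(dimethyl)silyl]-3-methyl-6-[(3S)-6-methyl-3-{[(2Z)-2-methylbut-2-enoyl]oxy}hepta-1,5-dien-2-yl]-2-oxocyclohex-3-en-1-yl (2Z)-2-methylbut-2-enoate | C=C([C@H](CC=C(C)C)OC(=O)/C(C)=C\C)[C@@H]1CC([Si](C)(C)Cc2ccccc2)=C(C)C(=O)[C@H]1OC(=O)/C(C)=C\C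
F6 | step 10 | (1S,2S,6S)-4-[benzyl(dimethyl)silyl]-2-hydroxy-3-methyl-6-[(3S)-6-methyl-3-{[(2Z)-2-methylbut-2-enoyl]oxy}hepta-1,5-dien-2-yl]cyclohex-3-en-1-yl (2Z)-2-methylbut-2-enoate | C=C([C@H](CC=C(C)C)OC(=O)/C(C)=C\C)[C@@H]1CC([Si](C)(C)Cc2ccccc2)=C(C)[C@H](O)[C@H]1OC(=O)/C(C)=C\C
F7 | step 10 | epoxysilane analogue of 22 carrying benzyl(dimethyl)silyl in place of hydrogen on the epoxide carbon C6 of the bicycle, silicon on the face opposite the epoxide oxygen | C=C([C@H](CC=C(C)C)OC(=O)/C(C)=C\C)[C@@H]1C[C@]2([Si](C)(C)Cc3ccccc3)O[C@]2(C)[C@H](O)[C@H]1OC(=O)/C(C)=C\C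
F8 | step 6 | {[(3S)-3-[(3S)-3-{[tert-butyl(dimethyl)silyl]oxy}-6-methylhepta-1,5-dien-2-yl]cyclobut-1-en-1-yl]oxy}triethylsilane | C=C([C@H](CC=C(C)C)O[Si](C)(C)C(C)(C)C)[C@H]1CC(O[Si](CC)(CC)CC)=C1
F9 | step 6 | (2R,3R)-3-[(3S)-3-{[tert-butyl(dimethyl)silyl]oxy}-6-methylhepta-1,5-dien-2-yl]-2-[(triethylsilyl)oxy]cyclobutan-1-one | C=C([C@H](CC=C(C)C)O[Si](C)(C)C(C)(C)C)[C@H]1CC(=O)[C@@H]1O[Si](CC)(CC)CC
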